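The meso 3,3''-biflavanone is disconnected at both aryl ether bonds O1–C8a, leaving C2-oxygen nucleophiles and 2-fluoroaryl ketones. In the precursor a diisopropylsilylene bridges the two carbinol oxygens of an (R,S)-configured 2,3-diaroyl-1,4-diarylbutane-1,4-diol (a seven-membered dioxasilepane), so the heterochiral pairing is fixed by the tether. Fluoride releases the alkoxides, each of which displaces the fluorine on C8a, the benzo-ring carbon ortho to the C4 ketone, closing both pyranone rings in one operation while the acidic C3 and C3'' centres settle trans to the C2 aryl groups. Silicon leaves as iPr2SiF2, and fluoride is regenerated by each ring closure.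

Key step: step 6

Assumption: 1-[4-(benzyloxy)-2-fluorophenyl]ethan-1-one is taken as a purchasable catalogue compound.

Step 1
Reactants: 1 1-[4-(benzyloxy)-2-fluorophenyl]ethan-1-one; 2 4-(benzyloxy)benzaldehyde
Product: 3 (E)-1-[4-(benzyloxy)-2-fluorophenyl]-3-[4-(benzyloxy)phenyl]prop-2-en-1-one
Conditions: NaOH (aq.), EtOH, 0 °C → rt
Reagents that add atoms: none
Why: Claisen–Schmidt condensation: the enolate of methyl ketone 1 adds to the non-enolisable aldehyde 2 and E1cB loss of water gives the conjugated (E)-enone, with no stereocentre formed and the aryl fluoride untouched at room temperature.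

Step 2
Reactants: 3 (E)-1-[4-(benzyloxy)-2-fluorophenyl]-3-[4-(benzyloxy)phenyl]prop-2-en-1-one
Product: 5 (S)-1-[4-(benzyloxy)-2-fluorophenyl]-3-[4-(benzyloxy)phenyl]-3-hydroxypropan-1-one, via (S)-β-boryl ketone 4 (not isolated)
Conditions: CuCl (3 mol %), NaOtBu (3 mol %), (R)-1-[(Sp)-2-(diphenylphosphino)ferrocenyl]ethyldicyclohexylphosphine (3 mol %), B2pin2 (1.1 equiv), MeOH (2 equiv), THF, rt; then NaBO3·4H2O, THF/H2O, rt
Reagents that add atoms: bis(pinacolato)diboron, CC1(C)OB(OC1(C)C)B1OC(C)(C)C(C)(C)O1 (boryl group of 4); sodium perborate, [Na+].[O-]OB=O (hydroxyl oxygen of 5)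
Why: Copper-catalysed asymmetric conjugate borylation of the enone followed by perborate oxidation of the C–B bond with retention (a formal enantioselective hydration): the bisphosphine-bound Cu–Bpin species adds boron to one face of the β-carbon and so sets the carbinol centre, taken here as (S), and because step 3 uses the antipodal ligand 5 and 7 are mirror images whichever sense holds.

Step 3
Reactants: 3 (E)-1-[4-(benzyloxy)-2-fluorophenyl]-3-[4-(benzyloxy)phenyl]prop-2-en-1-one
Product: 7 (R)-1-[4-(benzyloxy)-2-fluorophenyl]-3-[4-(benzyloxy)phenyl]-3-hydroxypropan-1-one, via (R)-β-boryl ketone 6 (not isolated)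
Conditions: CuCl (3 mol %), NaOtBu (3 mol %), (S)-1-[(Rp)-2-(diphenylphosphino)ferrocenyl]ethyldicyclohexylphosphine (3 mol %), B2pin2 (1.1 equiv), MeOH (2 equiv), THF, rt; then NaBO3·4H2O, THF/H2O, rt
Reagents that add atoms: bis(pinacolato)diboron, CC1(C)OB(OC1(C)C)B1OC(C)(C)C(C)(C)O1 (boryl group of 6); sodium perborate, [Na+].[O-]OB=O (hydroxyl oxygen of 7)
Why: The same copper-catalysed asymmetric conjugate borylation and stereoretentive C–B oxidation as in step 2, run with the mirror-image ligand so that the opposite face of the β-carbon is borylated and the enantiomeric carbinol centre is set.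

Step 4
Reactants: 5 (S)-1-[4-(benzyloxy)-2-fluorophenyl]-3-[4-(benzyloxy)phenyl]-3-hydroxypropan-1-one; 7 (R)-1-[4-(benzyloxy)-2-fluorophenyl]-3-[4-(benzyloxy)phenyl]-3-hydroxypropan-1-one
Product: 9 (3R,3'S)-3,3'-{[di(propan-2-yl)silanediyl]bis(oxy)}bis{1-[4-(benzyloxy)-2-fluorophenyl]-3-[4-(benzyloxy)phenyl]propan-1-one} (meso), via chlorosilyl ether 8 (not isolated)
Conditions: 5 added slowly to iPr2SiCl2 (3 equiv), imidazole, CH2Cl2, 0 °C; excess iPr2SiCl2 removed in vacuo; then 7, imidazole, DMAP (cat.), DMF, rt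
Reagents that add atoms: dichlorodi(propan-2-yl)silane, CC(C)[Si](Cl)(Cl)C(C)C
Why: Stepwise silyl ether formation to a mixed dialkoxysilane (silaketal tether): the bulky isopropyl groups and the excess of dichlorosilane stop the first silylation at monochloride 8, the opposite enantiomer is then attached at the second Si–Cl bond, and since only O–Si bonds are formed both carbinol centres are retained, so that the (R,S) pairing of the target is fixed here.

Step 5
Reactants: 9 (3R,3'S)-3,3'-{[di(propan-2-yl)silanediyl]bis(oxy)}bis{1-[4-(benzyloxy)-2-fluorophenyl]-3-[4-(benzyloxy)phenyl]propan-1-one}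
Product: 11 [(4R,7S)-4,7-bis[4-(benzyloxy)phenyl]-2,2-di(propan-2-yl)-1,3,2-dioxasilepane-5,6-diyl]bis{[4-(benzyloxy)-2-fluorophenyl]methanone} (4,7-cis; mixture of C5/C6 epimers), via dilithium bis-enolate 10 (not isolated)
Conditions: LiN(iPr)2 (2.1 equiv), THF, −78 °C; then CuCl2 (2.2 equiv, as a DMF solution), −78 → −40 °C, high dilution
Reagents that add atoms: none
Why: Intramolecular oxidative coupling of ketone enolates mediated by CuCl2: one-electron oxidation of bis-enolate 10 joins the two α-carbons in a seven-membered ring held by the tether, the two new α-keto centres (C5, C6) arise without control and are accepted as a mixture because both are re-set in step 6, and the carbinol centres C4 and C7 are not touched.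

Step 6
Reactants: 11 [(4R,7S)-4,7-bis[4-(benzyloxy)phenyl]-2,2-di(propan-2-yl)-1,3,2-dioxasilepane-5,6-diyl]bis{[4-(benzyloxy)-2-fluorophenyl]methanone}
Product: 14 (2S,2'R,3R,3'S)-7,7'-bis(benzyloxy)-2,2'-bis[4-(benzyloxy)phenyl]-[3,3'-bichromane]-4,4'-dione (meso), via ring-opened diol 12 (not isolated), via half-closed flavanone 13 (not isolated)
Conditions: Bu4NF (1.0 M in THF, 2.2 equiv), THF, 0 → 40 °C
Reagents that add atoms: none
Why: Fluoride attacks silicon of the dioxasilepane and frees a secondary benzylic alkoxide, which adds to the fluorine-bearing aryl carbon ortho to the ketone (Meisenheimer anion delocalised into the C4 carbonyl) and expels fluoride, forming the O1–C8a bond; the expelled fluoride cleaves the second Si–O bond and the sequence repeats, so that silicon leaves as iPr2SiF2. The closest known reaction types are the intramolecular SNAr etherification of 2-fluoroaryl ketones to chroman-4-ones and the fluoride-mediated desilylative formation of aryl ethers from silyl ethers and fluoroarenes. Each pyranone ring closes in a 6-exo-trig addition–elimination (attack at C8a, whose C8a=C8 bond lies outside the new ring). No stereocentre is made at C2 or C2'', whose configurations come unchanged from 5 and 7 because only their oxygen atoms react; C3 and C3'' are equilibrated through their enolates by the basic medium to the 2,3-trans diequatorial arrangement in each ring, which together with (2S,2''R) gives the meso (2S,3R,2''R,3''S) isomer. The step needs O-arylation to outrun retro-aldol cleavage of the β-alkoxy ketones and ring-opening of the product by retro-oxa-Michael reaction; the six-membered transition state, the ortho-carbonyl activation, the single fluorine on each ring and the mild fluoride base are what should secure this.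

Step 7
Reactants: 14 (2S,2'R,3R,3'S)-7,7'-bis(benzyloxy)-2,2'-bis[4-(benzyloxy)phenyl]-[3,3'-bichromane]-4,4'-dione
Product: 15 (2S,2'R,3R,3'S)-7,7'-dihydroxy-2,2'-bis(4-hydroxyphenyl)-[3,3'-bichromane]-4,4'-dione (meso; CNP0231820.1)
Conditions: H2 (1 atm), Pd/C (10 wt %), THF/MeOH, rt
Reagents that add atoms: none
Why: Hydrogenolysis of the four aryl benzyl ethers over palladium should be faster at 1 atm and room temperature than reduction of the aryl ketones or cleavage of the cyclic C2–O1 benzylic ethers, and under these neutral conditions none of the four stereocentres can epimerise.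

Compound list
1 | 1-[4-(benzyloxy)-2-fluorophenyl]ethan-1-one | CC(=O)c1ccc(OCc2ccccc2)cc1F | starting material
2 | 4-(benzyloxy)benzaldehyde | O=Cc1ccc(OCc2ccccc2)cc1 | starting material
3 | (E)-1-[4-(benzyloxy)-2-fluorophenyl]-3-[4-(benzyloxy)phenyl]prop-2-en-1-one | O=C(/C=C/c1ccc(OCc2ccccc2)cc1)c1ccc(OCc2ccccc2)cc1F | intermediate
4 | (S)-1-[4-(benzyloxy)-2-fluorophenyl]-3-[4-(benzyloxy)phenyl]-3-(4,4,5,5-tetramethyl-1,3,2-dioxaborolan-2-yl)propan-1-one (not isolated) | CC1(C)OB(OC1(C)C)[C@@H](CC(=O)c1ccc(OCc2ccccc2)cc1F)c1ccc(OCc2ccccc2)cc1 | intermediate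
5 | (S)-1-[4-(benzyloxy)-2-fluorophenyl]-3-[4-(benzyloxy)phenyl]-3-hydroxypropan-1-one | O[C@@H](CC(=O)c1ccc(OCc2ccccc2)cc1F)c1ccc(OCc2ccccc2)cc1 | intermediate
6 | (R)-1-[4-(benzyloxy)-2-fluorophenyl]-3-[4-(benzyloxy)phenyl]-3-(4,4,5,5-tetramethyl-1,3,2-dioxaborolan-2-yl)propan-1-one (not isolated) | CC1(C)OB(OC1(C)C)[C@H](CC(=O)c1ccc(OCc2ccccc2)cc1F)c1ccc(OCc2ccccc2)cc1 | intermediate
7 | (R)-1-[4-(benzyloxy)-2-fluorophenyl]-3-[4-(benzyloxy)phenyl]-3-hydroxypropan-1-one | O[C@H](CC(=O)c1ccc(OCc2ccccc2)cc1F)c1ccc(OCc2ccccc2)cc1 | intermediate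
8 | (S)-1-[4-(benzyloxy)-2-fluorophenyl]-3-[4-(benzyloxy)phenyl]-3-{[chlorodi(propan-2-yl)silyl]oxy}propan-1-one (not isolated) | CC(C)[Si](Cl)(C(C)C)O[C@@H](CC(=O)c1ccc(OCc2ccccc2)cc1F)c1ccc(OCc2ccccc2)cc1 | intermediate
9 | (3R,3'S)-3,3'-{[di(propan-2-yl)silanediyl]bis(oxy)}bis{1-[4-(benzyloxy)-2-fluorophenyl]-3-[4-(benzyloxy)phenyl]propan-1-one}, meso | CC(C)[Si](C(C)C)(O[C@@H](CC(=O)c1ccc(OCc2ccccc2)cc1F)c1ccc(OCc2ccccc2)cc1)O[C@H](CC(=O)c1ccc(OCc2ccccc2)cc1F)c1ccc(OCc2ccccc2)cc1 | intermediate
10 | dilithium (Z,Z)-bis-enolate of 9 (not isolated) | CC(C)[Si](C(C)C)(O[C@@H](/C=C(\O[Li])c1ccc(OCc2ccccc2)cc1F)c1ccc(OCc2ccccc2)cc1)O[C@H](/C=C(\O[Li])c1ccc(OCc2ccccc2)cc1F)c1ccc(OCc2ccccc2)cc1 | intermediate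
11 | [(4R,7S)-4,7-bis[4-(benzyloxy)phenyl]-2,2-di(propan-2-yl)-1,3,2-dioxasilepane-5,6-diyl]bis{[4-(benzyloxy)-2-fluorophenyl]methanone}, 4,7-cis, mixture of epimers at C5 and C6 | CC(C)[Si]1(C(C)C)O[C@H](c2ccc(OCc3ccccc3)cc2)C(C(=O)c2ccc(OCc3ccccc3)cc2F)C(C(=O)c2ccc(OCc3ccccc3)cc2F)[C@H](c2ccc(OCc3ccccc3)cc2)O1 | intermediate
12 | 1,4-bis[4-(benzyloxy)-2-fluorophenyl]-2,3-bis{[4-(benzyloxy)phenyl](hydroxy)methyl}butane-1,4-dione with one (S)- and one (R)-carbinol carbon, mixture of epimers at C2 and C3, present as its alkoxide (not isolated) | O[C@H](c1ccc(OCc2ccccc2)cc1)C(C(=O)c1ccc(OCc2ccccc2)cc1F)C(C(=O)c1ccc(OCc2ccccc2)cc1F)[C@@H](O)c1ccc(OCc2ccccc2)cc1 | intermediate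
13 | 7-(benzyloxy)-3-{1-[4-(benzyloxy)-2-fluorophenyl]-3-[4-(benzyloxy)phenyl]-3-hydroxy-1-oxopropan-2-yl}-2-[4-(benzyloxy)phenyl]chroman-4-one, (2S) in the ring and (R) at the open-chain carbinol, racemic (one enantiomer drawn), epimer mixture at the two α-keto carbons (not isolated) | O=C1c2ccc(OCc3ccccc3)cc2O[C@H](c2ccc(OCc3ccccc3)cc2)C1C(C(=O)c1ccc(OCc2ccccc2)cc1F)[C@@H](O)c1ccc(OCc2ccccc2)cc1 | intermediate
14 | (2S,2'R,3R,3'S)-7,7'-bis(benzyloxy)-2,2'-bis[4-(benzyloxy)phenyl]-[3,3'-bichromane]-4,4'-dione, meso, 2,3-trans in both rings | O=C1c2ccc(OCc3ccccc3)cc2O[C@H](c2ccc(OCc3ccccc3)cc2)[C@H]1[C@@H]1C(=O)c2ccc(OCc3ccccc3)cc2O[C@H]1c1ccc(OCc2ccccc2)cc1 | intermediate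
15 | (2S,2'R,3R,3'S)-7,7'-dihydroxy-2,2'-bis(4-hydroxyphenyl)-[3,3'-bichromane]-4,4'-dione, meso (CNP0231820.1) | O=C1c2ccc(O)cc2O[C@H](c2ccc(O)cc2)[C@H]1[C@@H]1C(=O)c2ccc(O)cc2O[C@H]1c1ccc(O)cc1 | target

Total step count: 7
Longest linear sequence: 6 steps (steps 1, 2, 4, 5, 6, 7; step 3 is a parallel branch from 3)

Steps most likely to fail

Step 5. The lithium enolates may lose the β-silyloxy group by E1cB elimination before they are oxidised, or intermolecular coupling may outrun closure of the seven-membered ring. The fallback sets out from 9 and comes back at 11. Soft enolisation of 9 with Me3SiOTf/Et3N (CH2Cl2, 0 °C) should give the bis(trimethylsilyl enol ether) of 9 F1 without a metal enolate ever being formed. Oxidation of F1 with Cu(OTf)2/Cu2O (MeCN, 0 °C, high dilution) should then join the two enol carbons by way of an enol-ether radical cation (oxidative coupling of silyl enol ethers) and deliver 11.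

Step 6. Retro-aldol fragmentation of the freed β-alkoxy ketones may compete with the ring closures, or the C2 configuration may erode through base-induced ring-opening and re-closure of the product during the fluoride treatment. The fallback sets out from 11 and comes back at 14. The silylene is removed without base by HF·pyridine (THF/pyridine, 0 °C) and diol 12 is isolated. Irreversible deprotonation with NaH (2.2 equiv, DMF, 0 °C → rt) then gives chelated sodium aldolates, which should close through 13 to 14 by the same SNAr, the excess alkoxide again equilibrating C3 and C3''. Unmasking and ring closure are thus separated, and the alkoxide is made by deprotonation instead of desilylation.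

Step 4. Exchange at silicon during the first stage may give the symmetric bis-ether of 5, which would lead to the C2-symmetric diastereomer, or the second, hindered silylation may stall. The fallback sets out from 5 and comes back at 9. Alcohol 5 is silylated with iPr2SiHCl/imidazole (DMF, rt) to the hydridosilyl ether of 5 F2, which can be purified. NBS (CH2Cl2, 0 °C) converts its Si–H into Si–Br, giving the bromosilyl ether of 5 F3 in solution, and addition of 7 with imidazole and DMAP should give 9.

Further compounds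
F1 | step 5 | (Z,Z)-bis(trimethylsilyl enol ether) of 9 | CC(C)[Si](C(C)C)(O[C@@H](/C=C(\O[Si](C)(C)C)c1ccc(OCc2ccccc2)cc1F)c1ccc(OCc2ccccc2)cc1)O[C@H](/C=C(\O[Si](C)(C)C)c1ccc(OCc2ccccc2)cc1F)c1ccc(OCc2ccccc2)cc1
F0 | step 6 | none | none
F2 | step 4 | (S)-1-[4-(benzyloxy)-2-fluorophenyl]-3-[4-(benzyloxy)phenyl]-3-{[di(propan-2-yl)silyl]oxy}propan-1-one | CC(C)[SiH](C(C)C)O[C@@H](CC(=O)c1ccc(OCc2ccccc2)cc1F)c1ccc(OCc2ccccc2)cc1
F3 | step 4 | (S)-1-[4-(benzyloxy)-2-fluorophenyl]-3-[4-(benzyloxy)phenyl]-3-{[bromodi(propan-2-yl)silyl]oxy}propan-1-one | CC(C)[Si](Br)(C(C)C)O[C@@H](CC(=O)c1ccc(OCc2ccccc2)cc1F)c1ccc(OCc2ccccc2)cc1
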